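**Assumption:** Bleochrin B has no stereocentre and no stereogenic axis, so "single enantiomer" is read as the one achiral constitution drawn; no configuration has to be set.

**Retrosynthetic overview**
1. Last cuts: the three ring A–CH2 bonds, taken one per step, each giving 4-hydroxybenzyl alcohol 12 and leading back through 14 and 13 to triol 11 (three Friedel–Crafts benzylations; only ring A, a resorcinol monoether, is nucleophilic enough).
2. Key cut: the ring A C–OH bond, giving diphenol 8, whose ring A is a plain 3-alkylanisole. C–H to C–O at its one unhindered C–H sets the OMe/OH pattern without desymmetrising a resorcinol and activates ring A for the benzylations.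
3. Bibenzyl aryl–CH2 bond: aryl bromide 5 plus 3-vinylanisole 6 (hydroboration, B-alkyl Suzuki–Miyaura).
4. Ring B–CH2–ring C diarylmethane: aldehyde 1 plus Grignard 2 (addition, ionic hydrogenation), then O-demethylation before ring A and its OMe enter.
5. No ring is built. All six benzene rings are bought and joined in the order ring C to ring B, then ring A, then the three 4-hydroxybenzyl rings.

Ring A is the central ring, ring B the other bibenzyl ring, ring C the 4-hydroxybenzyl ring on ring B. Ring A positions are numbered as in phenol 11 (C1 OH, C3 chain, C5 OMe).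

**Route**

Step 1
Reactants: 1 2-bromo-4-methoxybenzaldehyde; 2 4-methoxyphenylmagnesium bromide
Product: 4 2-bromo-4-methoxy-1-(4-methoxybenzyl)benzene, via diarylmethanol 3 (not isolated)
Conditions: 2 (1.15 equiv, 0.5 M), THF, 0 °C; cold 0.5 M HCl; crude 3, Et3SiH (2 equiv), TFA (4 equiv), CH2Cl2, 0 °C to rt
Reagents that add atoms: none
Why: Grignard 1,2-addition gives a doubly benzylic carbinol whose cation, stabilised by two para-methoxyaryl groups, is reduced by Et3SiH (ionic hydrogenation); the aryl bromide is untouched and the transient carbinol stereocentre is erased.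

Step 2
Reactants: 4 2-bromo-4-methoxy-1-(4-methoxybenzyl)benzene
Product: 5 3-bromo-4-(4-hydroxybenzyl)phenol
Conditions: BBr3 (3 equiv), CH2Cl2, −78 °C to rt; H2O
Reagents that add atoms: none
Why: BBr3 ether cleavage removes both aryl methyl groups at this stage, before ring A is attached, so the one methoxy group of the target never meets a dealkylating reagent.

Step 3
Reactants: 5 3-bromo-4-(4-hydroxybenzyl)phenol; 6 1-ethenyl-3-methoxybenzene (3-vinylanisole)
Product: 8 4-(4-hydroxybenzyl)-3-[2-(3-methoxyphenyl)ethyl]phenol, via alkylborane 7 (not isolated)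
Conditions: 6 (1.5 equiv), 9-BBN (1.5 equiv), THF, 0 °C to rt; then 5, Pd(dppf)Cl2 (5 mol %), K3PO4 (3 M aq, 5 equiv), DMF, 70 °C
Reagents that add atoms: none
Why: 9-BBN hydroborates the styrene anti-Markovnikov and the B-alkyl-9-BBN then undergoes B-alkyl Suzuki–Miyaura coupling with the aryl bromide, giving the saturated two-carbon bridge directly; the phenols are carried as phenoxides.

Step 4
Reactants: 8 4-(4-hydroxybenzyl)-3-[2-(3-methoxyphenyl)ethyl]phenol
Product: 11 3-[2-[5-hydroxy-2-(4-hydroxybenzyl)phenyl]ethyl]-5-methoxyphenol, via bis(triethylsilyl) ether 9 (not isolated), via arylboronate 10 (not isolated)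
Conditions: Et3SiH (2.2 equiv), [Ir(OMe)(cod)]2 (1.5 mol %), THF, 60 °C (H2 off), volatiles removed; 4,4'-di-tert-butyl-2,2'-bipyridine (dtbpy, 3 mol %), B2pin2 (0.8 equiv), THF, 80 °C; then 2 M NaOH, 30% H2O2, 0 °C
Reagents that add atoms: hydrogen peroxide, OO
Why: Proposed new method: one monovalent iridium methoxide precatalyst serves two cycles in one flask; first it dehydrocouples both phenols with the tertiary silane (Ir–OAr + H–SiEt3 gives ArO–SiEt3 + Ir–H, then Ir–H + ArOH gives Ir–OAr + H2), then dtbpy and B2pin2 turn the iridium hydrides into the usual trivalent iridium tris(boryl) catalyst for sterically ruled C–H borylation; the bulky, non-directing OSiEt3 groups are chosen over the known traceless O–Bpin mask (which steers borylation ortho to oxygen) and over ArO–SiEt2H (which directs ortho-borylation), they close every C–H next to oxygen on rings B and C, all other C–H bonds there are ortho to a carbon substituent, so C5–H of ring A, the only one of eleven aromatic C–H bonds flanked by two hydrogens, is borylated, and alkaline H2O2 then makes the C–O bond by 1,2-aryl shift from boron to oxygen and hydrolyses both silyl ethers; closest known reaction type: the one-pot Ir-catalysed C–H borylation/oxidation of 1,3-disubstituted arenes to 3,5-disubstituted phenols (with traceless N–Bpin masking) together with Ir-catalysed silane alcoholysis; no stereocentre is formed.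

Step 5
Reactants: 11 3-[2-[5-hydroxy-2-(4-hydroxybenzyl)phenyl]ethyl]-5-methoxyphenol; 12 4-hydroxybenzyl alcohol
Product: 13 4-(4-hydroxybenzyl)-3-[2-[5-hydroxy-2-(4-hydroxybenzyl)phenyl]ethyl]-5-methoxyphenol
Conditions: 12 (1.0 equiv, added over 3 h), TsOH·H2O (2 mol %), 1,1,1,3,3,3-hexafluoropropan-2-ol (HFIP), 0 °C to rt; aq NaHCO3; SiO2 (C2 isomer kept with 13)
Reagents that add atoms: none
Why: Acid-catalysed dehydrative Friedel–Crafts benzylation through the 4-hydroxybenzyl cation/para-quinone methide in cation-stabilising HFIP: ring A, the only ring with two oxygen donors, is far more nucleophilic than any mono-oxygenated ring, and with one equivalent of 12 fed slowly the first benzyl group goes to a site that is para to one oxygen and ortho to the other, chiefly C4 para to the free OH; the C2 isomer formed beside it is not removed because both give 14 in step 6.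

Step 6
Reactants: 13 4-(4-hydroxybenzyl)-3-[2-[5-hydroxy-2-(4-hydroxybenzyl)phenyl]ethyl]-5-methoxyphenol; 12 4-hydroxybenzyl alcohol
Product: 14 2,4-bis(4-hydroxybenzyl)-3-[2-[5-hydroxy-2-(4-hydroxybenzyl)phenyl]ethyl]-5-methoxyphenol
Conditions: 12 (1.1 equiv, added over 3 h), TsOH·H2O (5 mol %), HFIP, rt; aq NaHCO3; SiO2
Reagents that add atoms: none
Why: The same Friedel–Crafts benzylation at the second para-activated site: C2 of 13, ortho to the free OH and para to OMe, is now the most nucleophilic aromatic carbon in the molecule, and the C2 isomer carried along from step 5 reacts at C4 to give the same 14.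

Step 7
Reactants: 14 2,4-bis(4-hydroxybenzyl)-3-[2-[5-hydroxy-2-(4-hydroxybenzyl)phenyl]ethyl]-5-methoxyphenol; 12 4-hydroxybenzyl alcohol
Product: 15 Bleochrin B (2,4,6-tris(4-hydroxybenzyl)-3-[2-[5-hydroxy-2-(4-hydroxybenzyl)phenyl]ethyl]-5-methoxyphenol)
Conditions: 12 (1.3 equiv, added over 4 h), TsOH·H2O (10 mol %), HFIP, 45 °C; aq NaHCO3; reversed-phase chromatography
Reagents that add atoms: none
Why: Third Friedel–Crafts benzylation at C6, the last free site of ring A: it is ortho to both oxygens and para to neither, so it is the slowest of the three and needs more acid and 45 °C, but it is still the only free aromatic position that carries two oxygen donors, and slow feeding of 12 keeps self-condensation of the reagent down.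

**Compound list**
1 | 2-bromo-4-methoxybenzaldehyde | COc1ccc(C=O)c(Br)c1 | starting material
2 | 4-methoxyphenylmagnesium bromide | COc1ccc([Mg]Br)cc1 | starting material
3 | (2-bromo-4-methoxyphenyl)(4-methoxyphenyl)methanol (racemic, transient) | COc1ccc(C(O)c2ccc(OC)cc2)c(Br)c1 | intermediate
4 | 2-bromo-4-methoxy-1-(4-methoxybenzyl)benzene | COc1ccc(Cc2ccc(OC)cc2)c(Br)c1 | intermediate
5 | 3-bromo-4-(4-hydroxybenzyl)phenol | Oc1ccc(Cc2ccc(O)cc2)c(Br)c1 | intermediate
6 | 1-ethenyl-3-methoxybenzene (3-vinylanisole) | COc1cccc(C=C)c1 | starting material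
7 | 9-[2-(3-methoxyphenyl)ethyl]-9-borabicyclo[3.3.1]nonane | COc1cccc(CCB2C3CCCC2CCC3)c1 | intermediate
8 | 4-(4-hydroxybenzyl)-3-[2-(3-methoxyphenyl)ethyl]phenol | COc1cccc(CCc2cc(O)ccc2Cc2ccc(O)cc2)c1 | intermediate
9 | bis(triethylsilyl) ether of 8 | COc1cccc(CCc2cc(O[Si](CC)(CC)CC)ccc2Cc2ccc(O[Si](CC)(CC)CC)cc2)c1 | intermediate
10 | ring A 5-(pinacolatoboryl) derivative of 9 | COc1cc(B2OC(C)(C)C(C)(C)O2)cc(CCc2cc(O[Si](CC)(CC)CC)ccc2Cc2ccc(O[Si](CC)(CC)CC)cc2)c1 | intermediate
11 | 3-[2-[5-hydroxy-2-(4-hydroxybenzyl)phenyl]ethyl]-5-methoxyphenol | COc1cc(O)cc(CCc2cc(O)ccc2Cc2ccc(O)cc2)c1 | intermediate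
12 | 4-hydroxybenzyl alcohol | OCc1ccc(O)cc1 | starting material
13 | 4-(4-hydroxybenzyl)-3-[2-[5-hydroxy-2-(4-hydroxybenzyl)phenyl]ethyl]-5-methoxyphenol | COc1cc(O)cc(CCc2cc(O)ccc2Cc2ccc(O)cc2)c1Cc1ccc(O)cc1 | intermediate
14 | 2,4-bis(4-hydroxybenzyl)-3-[2-[5-hydroxy-2-(4-hydroxybenzyl)phenyl]ethyl]-5-methoxyphenol | COc1cc(O)c(Cc2ccc(O)cc2)c(CCc2cc(O)ccc2Cc2ccc(O)cc2)c1Cc1ccc(O)cc1 | intermediate
15 | Bleochrin B | COc1c(Cc2ccc(O)cc2)c(O)c(Cc2ccc(O)cc2)c(CCc2cc(O)ccc2Cc2ccc(O)cc2)c1Cc1ccc(O)cc1 | target

**Totals**
Total step count: 7. Longest linear sequence: 7 steps (1 → 4 → 5 → 8 → 11 → 13 → 14 → 15).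

**Steps most likely to fail, with fallbacks**

Step 4 (the proposed new self-masking C–H hydroxylation). The risk is incomplete O-silylation or silane interference with the borylation catalyst, which would give borylation next to oxygen. The fallback buys the oxygen pattern of ring A and desymmetrises it by known chemistry. It sets out from 5. Commercial 3,5-dimethoxystyrene F1 is hydroborated with 9-BBN to 9-[2-(3,5-dimethoxyphenyl)ethyl]-9-borabicyclo[3.3.1]nonane F2, used in the flask. F2 is coupled with 5 under the conditions of step 3 to give 3-[2-(3,5-dimethoxyphenyl)ethyl]-4-(4-hydroxybenzyl)phenol F3. One of the two equivalent methyl ethers of F3 is then cleaved with NaSEt (5 equiv, DMF, 140 °C); the first phenoxide formed on ring A shuts off the second SN2 demethylation. This comes back to the route at 11.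

Step 7 (third benzylation, at the crowded position between the two oxygens of an otherwise fully substituted ring). The risk is that this site reacts so slowly that 12 is used up by condensation at its own ring or benzylates a mono-phenol ring. The fallback changes to a masked electrophile that cannot self-condense and adds a deprotection; it sets out from 14. Commercial 4-(hydroxymethyl)phenyl acetate F4 (1.5 equiv; TfOH 5 mol %, HFIP/MeNO2, 50 °C) has a ring deactivated by the acetate, so it can be pushed with stronger acid and heat without oligomerising. It alkylates C6 of ring A to give 6-(4-acetoxybenzyl)-2,4-bis(4-hydroxybenzyl)-3-[2-[5-hydroxy-2-(4-hydroxybenzyl)phenyl]ethyl]-5-methoxyphenol F5. K2CO3 in MeOH at rt then removes the acetate and comes back to the route at 15.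

Step 3 (B-alkyl Suzuki–Miyaura coupling on an unprotected, electron-rich, ortho-substituted bromodiphenol). The risk is slow oxidative addition and protodeboronation of 7. The fallback forms the bridge as an alkene and reduces it, setting out from 5 and using 6. A Heck reaction (Pd(OAc)2 5 mol %, P(o-tol)3, Et3N, DMF, 110 °C) gives 4-(4-hydroxybenzyl)-3-[(E)-2-(3-methoxyphenyl)ethenyl]phenol F6. Hydrogenation (H2 1 atm, Pd/C, EtOAc/MeOH, rt) then saturates the stilbene and comes back to the route at 8.

**Further compounds**
F1 | step 4 | 3,5-dimethoxystyrene (bought building block) | COc1cc(OC)cc(C=C)c1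
F2 | step 4 | 9-[2-(3,5-dimethoxyphenyl)ethyl]-9-borabicyclo[3.3.1]nonane | COc1cc(OC)cc(CCB2C3CCCC2CCC3)c1
F3 | step 4 | 3-[2-(3,5-dimethoxyphenyl)ethyl]-4-(4-hydroxybenzyl)phenol | COc1cc(OC)cc(CCc2cc(O)ccc2Cc2ccc(O)cc2)c1
F4 | step 7 | 4-(hydroxymethyl)phenyl acetate (bought building block) | CC(=O)Oc1ccc(CO)cc1
F5 | step 7 | 6-(4-acetoxybenzyl)-2,4-bis(4-hydroxybenzyl)-3-[2-[5-hydroxy-2-(4-hydroxybenzyl)phenyl]ethyl]-5-methoxyphenol | COc1c(Cc2ccc(OC(C)=O)cc2)c(O)c(Cc2ccc(O)cc2)c(CCc2cc(O)ccc2Cc2ccc(O)cc2)c1Cc1ccc(O)cc1
F6 | step 3 | 4-(4-hydroxybenzyl)-3-[(E)-2-(3-methoxyphenyl)ethenyl]phenol | COc1cccc(/C=C/c2cc(O)ccc2Cc2ccc(O)cc2)c1
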